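**Retrosynthetic overview**

Reading of the target (polypodane numbering: ring A = C1–C5, C10; ring B = C5–C10; C11 on C9; β = face of CH3-10): the SMILES puts H5 on the same face as CH3-10, i.e. a cis-fused decalin (5S,8R,9R,10S), with C11 and CH3-8 β and 8-OH α; the route is built for exactly this isomer.
Enabling feature: C9 lies between C8 and C10, so as a ketone it makes both α-carbons nucleophilic, and C5–C6–C7 becomes the matching bis-electrophile when C6 carries a temporary carboxyl as a 2-(bromomethyl)acrylate. In the cis-fused skeleton C5–C6 and the C3 oxygen are 1,3-diaxial on ring A, so this carboxyl can be tied to O3 as a δ-lactone (C3 carried as a carbinol).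
Key disconnections: C5–C10 and C7–C8 together (one-flask SN2′/Michael [3+3] annulation of an acyclic ketone onto the lactone); then loss of the C6 carboxyl, C9=O → C9=C11, C11–C12 (sulfone + farnesyl bromide), C23–O (allylic oxidation).
Ring order: temporary lactone (metathesis) → ring A → ring B (both in step 8) → lactone opened and its carbonyl carbon excised.
Stereocontrol: C3 (reagent-controlled prenylation) is relayed through the tether to C5, C10 and C8; C9 comes from hydroxyl-directed hydrogenation; C3 is oxidised to the ketone near the end.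

Key step: step 8

**Route**

Step 1
Reactants: 1 ethyl (S)-2-[(tert-butyldimethylsilyl)oxy]propanoate
Product: 2 (S)-2-[(tert-butyldimethylsilyl)oxy]-N-methoxy-N-methylpropanamide
Conditions: MeNH(OMe)·HCl, i-PrMgCl, THF, –20 → 0 °C
Reagents that add atoms: N,O-dimethylhydroxylamine hydrochloride, CNOC.Cl
Why: Weinreb amide formation by aminolysis of the ester with the chloromagnesium amide at low temperature, which should leave the α-silyloxy stereocentre untouched.

Step 2
Reactants: 2 Weinreb amide
Product: 3 (S)-2-[(tert-butyldimethylsilyl)oxy]pentan-3-one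
Conditions: EtMgBr, THF, 0 °C
Reagents that add atoms: ethylmagnesium bromide, CC[Mg]Br
Why: Grignard addition to a Weinreb amide stops at the ketone through the stable magnesium chelate.

Step 3
Reactants: 3 ethyl ketone; 4 2-(2-bromoethyl)-1,3-dioxolane
Product: 5 (2S)-2-[(tert-butyldimethylsilyl)oxy]-6-(1,3-dioxolan-2-yl)-4-methylhexan-3-one (C4 epimers)
Conditions: LiN(i-Pr)2, THF, –78 °C; then 4, HMPA, Bu4NI (cat.), –78 → –20 °C
Reagents that add atoms: none
Why: Kinetic enolisation of an α-silyloxy ethyl ketone occurs at the less hindered CH2 and the enolate is alkylated by SN2; the new centre (future C10) forms unselectively, which does not matter because it is re-enolised in step 8.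

Step 4
Reactants: 5 dioxolane ketone
Product: 6 (6S)-6-[(tert-butyldimethylsilyl)oxy]-4-methyl-5-oxoheptanal (C4 epimers)
Conditions: PPTS, acetone–H2O (4:1), 55 °C
Reagents that add atoms: water, O
Why: Mild acid-catalysed acetal hydrolysis, under which the secondary silyl ether and the ketone should survive.

Step 5
Reactants: 6 keto aldehyde
Product: 7 (2S,7R)-2-[(tert-butyldimethylsilyl)oxy]-7-hydroxy-4,8,8-trimethyldec-9-en-3-one (C4 epimers)
Conditions: (–)-Ipc2B(CH2CH=CMe2) [from (+)-α-pinene], Et2O, –78 °C; then HOCH2CH2NH2, 25 °C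
Reagents that add atoms: (–)-B-(3-methylbut-2-en-1-yl)diisopinocampheylborane, CC(C)=CCB(C1CC2CC(C1C)C2(C)C)C1CC2CC(C1C)C2(C)C
Why: Brown reverse prenylation (γ-selective allylboration through a chair six-membered transition state) adds chemoselectively to the aldehyde and sets the carbinol centre (future C3, R) by reagent control; the antipode of the reagent is chosen for this sense.

Step 6
Reactants: 7 homoallylic alcohol; 8 2-(bromomethyl)prop-2-enoic acid
Product: 9 (4R,9S)-9-[(tert-butyldimethylsilyl)oxy]-3,3,7-trimethyl-8-oxodec-1-en-4-yl 2-(bromomethyl)prop-2-enoate (C7 epimers)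
Conditions: DCC, DMAP (cat.), CH2Cl2, 0 → 25 °C
Reagents that add atoms: none
Why: Steglich esterification under neutral conditions, so neither the allylic bromide nor the enolisable ketone is touched.

Step 7
Reactants: 9 diene ester
Product: 10 (6R)-3-(bromomethyl)-6-{(5S)-5-[(tert-butyldimethylsilyl)oxy]-3-methyl-4-oxohexyl}-5,5-dimethyl-5,6-dihydro-2H-pyran-2-one (side-chain C3 epimers)
Conditions: second-generation Hoveyda–Grubbs catalyst (5 mol %), toluene (0.005 M), 80 °C
Reagents that add atoms: none
Why: Ring-closing metathesis of a 2-substituted acrylate with the vinyl group, helped by the gem-dimethyl group, closes the six-membered unsaturated lactone that serves as tether and bis-electrophile.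

Step 8
Reactants: 10 bromomethyl lactone
Product: 12 tricyclic keto-lactone (5β-H; 10β-CH3; 8α-OTBS; 8β-CH3; 9-oxo; lactone from the 3α-oxygen to the C6 carboxyl), via exo-methylene keto-lactone 11 (not isolated)
Conditions: KN(SiMe3)2 (2.2 equiv), THF (0.01 M), –78 → 0 °C; then AcOH
Reagents that add atoms: none
Why: The base enolises the ketone reversibly, but only the C10 enolate has a six-membered outlet: it adds 6-(enolexo)-exo-trig to C5 of the 2-(bromomethyl)acrylate lactone and the ester enolate expels bromide (overall SN2′) to give 11, whose ketone can now enolise only toward C8; that α-silyloxy enolate closes ring B by 6-endo-trig Michael addition of C8 to the new exocyclic methylene carbon C7. The closest known reaction type is the α,α′-annulation of ketones with 2-(bromomethyl)acrylates (SN2′ alkylation, then Michael addition), here with the acrylate tied to O3 so that the first closure is the familiar intramolecular Michael addition that gives bicyclo[3.3.1]nonanes. C5: the chain hangs from the lactone carbon C3, so C10 can reach C5 only on the face of the C3–C2 bond; C3 and C5 become bridgeheads of a 2-oxabicyclo[3.3.1]nonanone, which fixes C5–C6 axial and cis to O3, i.e. H5 cis to CH3-10. C10: in the chair transition state of ring A the enolate unit (C9) should sit equatorial and the methyl axial, and only this epimer places C9 gauche to C6 so that ring B can close at all. C8: dipole repulsion and A(1,3) strain should place the OTBS group anti to the enolate oxygen (syn to quaternary C10), and this in-plane group ends axial on the lactone (α) face when C8 bonds to C7 in the tethered chair, leaving the methyl equatorial (β). The step needs conjugate (C5) rather than carbonyl or oxygen attack and intra- rather than intermolecular capture: addition at C5 becomes irreversible by bromide loss, oxygen or C8 attack on C5 would need eight-membered rings, and high dilution suppresses the rest.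

Step 9
Reactants: 12 tricyclic keto-lactone
Product: 14 3α-hydroxy-8α-[(tert-butyldimethylsilyl)oxy]-4,4,8β,10β-tetramethyl-5β-decalin-9-one (polypodane numbering), via caesium carboxylate 13 (not isolated)
Conditions: CsOH·H2O, THF–H2O, 40 °C, evaporate; then 9-mesityl-10-methylacridinium tetrafluoroborate (5 mol %), PhSSPh (10 mol %), CF3CH2OH–H2O, 450 nm LED, 25 °C
Reagents that add atoms: none
Why: Saponification opens the bridged lactone and photoredox hydrodecarboxylation of the carboxylate salt (acridinium photo-oxidant, thiol hydrogen-atom donor) removes the temporary carbon and the C6 stereocentre; working on the salt avoids relactonisation.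

Step 10
Reactants: 14 hindered ketone
Product: 15 9(11)-methylene compound (3α-OH, 8α-OTBS)
Conditions: Cp2Ti(μ-CH2)(μ-Cl)AlMe2 (3 equiv), pyridine (cat.), THF–toluene, –40 → 25 °C
Reagents that add atoms: Tebbe reagent, C=[Ti](C1C=CC=C1)C1C=CC=C1.C[Al](C)Cl
Why: Tebbe methylenation (titanium methylidene [2+2] addition and cycloreversion) is suited to non-enolisable ketones flanked by quaternary carbons where Wittig reagents fail; it installs C11 without a new stereocentre.

Step 11
Reactants: 15 silyl ether
Product: 16 3α,8α-dihydroxy-9(11)-methylene compound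
Conditions: Bu4NF, THF, 60 °C
Reagents that add atoms: none
Why: Fluoride-induced desilylation frees the tertiary C8 hydroxyl needed as directing group, under non-acidic conditions that spare the allylic tertiary carbinol.

Step 12
Reactants: 16 allylic diol
Product: 18 9(11)-en-11-yl phenyl sulfone (vinyl sulfone; alkene geometry immaterial), via tertiary iodo sulfone 17 (not isolated)
Conditions: PhSO2Na, I2, EtOAc–H2O, 25 °C; then DBU, CH2Cl2, 0 °C
Reagents that add atoms: sodium benzenesulfinate, [Na+].[O-]S(=O)c1ccccc1
Why: Radical iodosulfonylation (the sulfonyl radical adds to the terminal carbon, iodine is transferred to C9) followed by dehydroiodination, which can only go toward C11 because C8 and C10 are quaternary; this places the sulfone needed for the chain coupling.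

Step 13
Reactants: 18 vinyl sulfone
Product: 19 11-(phenylsulfonyl) bicyclic diol (9α-H; C11 β; 3α-OH; 8α-OH; 5β-H)
Conditions: [Ir(cod)(PCy3)(py)]PF6 (10 mol %), H2 (1 atm), CH2Cl2, 25 °C
Reagents that add atoms: none
Why: Hydroxyl-directed homogeneous hydrogenation: the C8 hydroxyl binds iridium and hydrogen is delivered to the exocyclic alkene from the hydroxyl (α) face, so H9 should end α and C11 β whatever the conformational preference of the cis-decalin.

Step 14
Reactants: 19 sulfone; 20 (2E,6E)-farnesyl bromide
Product: 21 C11-farnesylated sulfone (C11 epimers)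
Conditions: n-BuLi (3.2 equiv), THF–HMPA, –78 °C; then 20 (1.2 equiv), –78 → –20 °C
Reagents that add atoms: none
Why: Julia-type coupling: the lithiated sulfone (both hydroxyls carried as lithium alkoxides) is alkylated by SN2 at the primary allylic bromide, which keeps the farnesyl double-bond geometry; the new C11 centre is erased in step 15.

Step 15
Reactants: 21 alkylated sulfone
Product: 22 3α,8α-dihydroxy-5β-polypoda-13E,17E,21-triene
Conditions: Na(Hg) (5%), Na2HPO4, MeOH–THF, –20 °C
Reagents that add atoms: none
Why: Reductive desulfonylation with sodium amalgam; the sulfone is not allylic, so no double-bond migration is expected.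

Step 16
Reactants: 22 diol
Product: 23 8α-hydroxy-5β-polypoda-13E,17E,21-trien-3-one
Conditions: Dess–Martin periodinane, NaHCO3, CH2Cl2, 0 → 25 °C
Reagents that add atoms: none
Why: Dess–Martin oxidation of the only secondary alcohol; the tertiary C8 hydroxyl and the alkenes are inert, and C5 cannot epimerise because C4 is quaternary.

Step 17
Reactants: 23 ketone
Product: 24 (21E)-8α,23-dihydroxy-5β-polypoda-13E,17E,21-trien-3-one (terminal allylic alcohol)
Conditions: SeO2 (0.2 equiv), t-BuOOH (3 equiv), salicylic acid (0.1 equiv), CH2Cl2, 25 °C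
Reagents that add atoms: tert-butyl hydroperoxide, CC(C)(C)OO
Why: Selenium dioxide-catalysed allylic oxidation (ene reaction, then [2,3]-sigmatropic shift) attacks the terminal isopropylidene group preferentially and oxidises its (E)-methyl, giving the (E)-allylic alcohol.

Step 18
Reactants: 24 allylic alcohol
Product: 25 target as specified (5S,8R,9R,10S; 13E,17E,21E)
Conditions: Ac2O, pyridine, DMAP (cat.), CH2Cl2, 0 °C
Reagents that add atoms: acetic anhydride, CC(=O)OC(C)=O
Why: Acetylation of the primary allylic alcohol; the hindered tertiary C8 hydroxyl should not react at 0 °C.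

**Compound list**

1 | ethyl (S)-2-[(tert-butyldimethylsilyl)oxy]propanoate | CCOC(=O)[C@H](C)O[Si](C)(C)C(C)(C)C | starting material
2 | (S)-2-[(tert-butyldimethylsilyl)oxy]-N-methoxy-N-methylpropanamide | CON(C)C(=O)[C@H](C)O[Si](C)(C)C(C)(C)C | intermediate
3 | (S)-2-[(tert-butyldimethylsilyl)oxy]pentan-3-one | CCC(=O)[C@H](C)O[Si](C)(C)C(C)(C)C | intermediate
4 | 2-(2-bromoethyl)-1,3-dioxolane | BrCCC1OCCO1 | starting material
5 | (2S)-2-[(tert-butyldimethylsilyl)oxy]-6-(1,3-dioxolan-2-yl)-4-methylhexan-3-one (C4 epimers) | CC(CCC1OCCO1)C(=O)[C@H](C)O[Si](C)(C)C(C)(C)C | intermediate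
6 | (6S)-6-[(tert-butyldimethylsilyl)oxy]-4-methyl-5-oxoheptanal (C4 epimers) | CC(CCC=O)C(=O)[C@H](C)O[Si](C)(C)C(C)(C)C | intermediate
7 | (2S,7R)-2-[(tert-butyldimethylsilyl)oxy]-7-hydroxy-4,8,8-trimethyldec-9-en-3-one (C4 epimers) | C=CC(C)(C)[C@H](O)CCC(C)C(=O)[C@H](C)O[Si](C)(C)C(C)(C)C | intermediate
8 | 2-(bromomethyl)prop-2-enoic acid | C=C(CBr)C(=O)O | starting material
9 | (4R,9S)-9-[(tert-butyldimethylsilyl)oxy]-3,3,7-trimethyl-8-oxodec-1-en-4-yl 2-(bromomethyl)prop-2-enoate (C7 epimers) | C=CC(C)(C)[C@H](OC(=O)C(=C)CBr)CCC(C)C(=O)[C@H](C)O[Si](C)(C)C(C)(C)C | intermediate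
10 | (6R)-3-(bromomethyl)-6-{(5S)-5-[(tert-butyldimethylsilyl)oxy]-3-methyl-4-oxohexyl}-5,5-dimethyl-5,6-dihydro-2H-pyran-2-one (side-chain C3 epimers) | BrCC1=CC(C)(C)[C@@H](CCC(C)C(=O)[C@H](C)O[Si](C)(C)C(C)(C)C)OC1=O | intermediate
11 | exo-methylene keto-lactone: ring A closed (C5–C10; 5β-H, 10β-CH3), lactone from 3α-O to the carboxyl on C6, exocyclic C6=C7, C10 carrying the (S)-2-(silyloxy)propanoyl group | C[C@H](O[Si](C)(C)C(C)(C)C)C(=O)[C@@]2(C)CC[C@@H](OC3=O)C(C)(C)[C@H]2C3=C | intermediate
12 | tricyclic keto-lactone: cis-fused decalin (5β-H, 10β-CH3), 9-oxo, 8α-OTBS, 8β-CH3, δ-lactone from 3α-O to the C6 carboxyl (C6 configuration immaterial) | O=C1[C@@]2(C)CC[C@@H](OC3=O)C(C)(C)[C@H]2C3C[C@@]1(C)O[Si](C)(C)C(C)(C)C | intermediate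
13 | caesium 3α-hydroxy-8α-[(tert-butyldimethylsilyl)oxy]-9-oxo-5β-decalin-6-carboxylate (4,4,8β,10β-tetramethyl; C6 configuration immaterial) | O=C1[C@@]2(C)CC[C@@H](O)C(C)(C)[C@H]2C(C(=O)[O-])C[C@@]1(C)O[Si](C)(C)C(C)(C)C.[Cs+] | intermediate
14 | 3α-hydroxy-8α-[(tert-butyldimethylsilyl)oxy]-4,4,8β,10β-tetramethyl-5β-decalin-9-one | O=C1[C@@]2(C)CC[C@@H](O)C(C)(C)[C@H]2CC[C@@]1(C)O[Si](C)(C)C(C)(C)C | intermediate
15 | 9(11)-methylene-3α-hydroxy-8α-silyloxy bicycle (5β-H) | C=C1[C@@]2(C)CC[C@@H](O)C(C)(C)[C@H]2CC[C@@]1(C)O[Si](C)(C)C(C)(C)C | intermediate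
16 | 9(11)-methylene-3α,8α-diol (5β-H, 8β-CH3, 10β-CH3) | C=C1[C@@]2(C)CC[C@@H](O)C(C)(C)[C@H]2CC[C@@]1(C)O | intermediate
17 | 9-iodo-11-(phenylsulfonyl)-3α,8α-diol (C9 configuration unspecified) | O=S(=O)(CC1(I)[C@@]2(C)CC[C@@H](O)C(C)(C)[C@H]2CC[C@@]1(C)O)c1ccccc1 | intermediate
18 | 11-(phenylsulfonyl)-9(11)-ene-3α,8α-diol (alkene geometry unspecified) | O=S(=O)(C=C1[C@@]2(C)CC[C@@H](O)C(C)(C)[C@H]2CC[C@@]1(C)O)c1ccccc1 | intermediate
19 | 11-(phenylsulfonyl)-3α,8α-diol (9α-H, C11 β, 5β-H) | O=S(=O)(C[C@@H]1[C@@]2(C)CC[C@@H](O)C(C)(C)[C@H]2CC[C@@]1(C)O)c1ccccc1 | intermediate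
20 | (2E,6E)-farnesyl bromide | CC(C)=CCC/C(C)=C/CC/C(C)=C/CBr | starting material
21 | 11-(phenylsulfonyl)-5β-polypoda-13E,17E,21-triene-3α,8α-diol (C11 epimers) | CC(C)=CCC/C(C)=C/CC/C(C)=C/CC(S(=O)(=O)c1ccccc1)[C@@H]1[C@@]2(C)CC[C@@H](O)C(C)(C)[C@H]2CC[C@@]1(C)O | intermediate
22 | 5β-polypoda-13E,17E,21-triene-3α,8α-diol | CC(C)=CCC/C(C)=C/CC/C(C)=C/CC[C@@H]1[C@@]2(C)CC[C@@H](O)C(C)(C)[C@H]2CC[C@@]1(C)O | intermediate
23 | 8α-hydroxy-5β-polypoda-13E,17E,21-trien-3-one | CC(C)=CCC/C(C)=C/CC/C(C)=C/CC[C@@H]1[C@@]2(C)CCC(=O)C(C)(C)[C@H]2CC[C@@]1(C)O | intermediate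
24 | (21E)-8α,23-dihydroxy-5β-polypoda-13E,17E,21-trien-3-one | OC/C(C)=C/CC/C(C)=C/CC/C(C)=C/CC[C@@H]1[C@@]2(C)CCC(=O)C(C)(C)[C@H]2CC[C@@]1(C)O | intermediate
25 | target as specified (5S,8R,9R,10S) | CC(=O)OC/C(C)=C/CC/C(C)=C/CC/C(C)=C/CC[C@@H]1[C@@]2(C)CCC(=O)C(C)(C)[C@H]2CC[C@@]1(C)O | target

**Step count and risks**

Total step count: 18. Longest linear sequence: 18 steps (1 → 25); compounds 4, 8 and 20 are purchased.

Steps most likely to fail:

Step 8. The first bond joins a fully substituted enolate carbon to a β-carbon next to the gem-dimethyl centre, so ring A closure may be slow enough for intermolecular SN2′ oligomerisation to compete. The sequence may also stall after ring A, or the second closure may pass through the other enolate geometry and erode the C8 configuration. Fallback, setting out from 10 and returning at 12: one equivalent of LiN(SiMe3)2 at –78 °C with acidic quench should give the monocyclised exo-methylene keto-lactone 11, which is isolated. Its ketone, enolisable only toward C8, is converted with Me3SiOTf/Et3N into the trimethylsilyl enol ether F1. TiCl4 in CH2Cl2 at –78 °C then closes ring B by an intramolecular Mukaiyama–Michael addition onto the α-methylene lactone, giving 12.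

Step 10. The [2+2] addition of the titanium methylidene may be blocked at a carbonyl flanked by two quaternary carbons, one carrying the bulky silyl ether, so that the reagent is consumed only by the free hydroxyl. Fallback, setting out from 14 and returning at 15: addition of Me3SiCH2Li/CeCl3 (THF, –78 °C; organocerium reagents add to very hindered non-enolisable ketones) should give the β-hydroxysilane F2, and KH in THF then effects Peterson elimination to 15.

Step 13. The electron-poor, heavily flanked vinyl sulfone may coordinate and hydrogenate sluggishly, allowing catalyst deactivation or undirected delivery from the wrong face.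

Further compounds
F1 | step 8 | C8 trimethylsilyl enol ether of keto-lactone 11 (enol ether geometry unspecified) | CC(O[Si](C)(C)C(C)(C)C)=C(O[Si](C)(C)C)[C@@]2(C)CC[C@@H](OC3=O)C(C)(C)[C@H]2C3=C
F2 | step 10 | 9-hydroxy-9-[(trimethylsilyl)methyl] adduct of ketone 14 (C9 configuration unspecified) | C[Si](C)(C)CC1(O)[C@@]2(C)CC[C@@H](O)C(C)(C)[C@H]2CC[C@@]1(C)O[Si](C)(C)C(C)(C)C
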